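**Plan**

- Retrosynthesis: the C6–C8 bond is cut first by putting the carboxyl carbon C7 back between C6 and C8, so ring B becomes a cyclohexanone (a 7-oxo-20-norkauranolide). Behind it are cut C16–O (hydration), the lactone C10–O bond with C5–H (iodolactonisation of C5=C10), C4–C18 (Birch methylation of an aromatic ring A), C6–C7 (benzylic acylation), C9–C10 (aryl conjugate addition), C13–C16 (Conia-ene-type closure) and C8–C15 (Birch alkylation of benzoic acid).
- Forward order: ring C from benzoic acid, ring D by gold-catalysed cyclisation, aromatic ring A attached at C9, ring B closed as a six-membered ketone, ring A dearomatised and lactonised, ring B contracted by deletion of C7 from the ring, C16 hydrated.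
- Enabling feature: in ring B (C5–C6–C8–C9–C10) C6 carries the exocyclic carboxyl carbon C7 and is bonded to the quaternary, non-enolisable C8. A ring-B ketone C6–C7(=O)–C8 can therefore take a diazo group only at C6, and only C8 can migrate, which is the retron of a Wolff ring contraction.
- Stereochemistry: C8/C13 from enzymatic desymmetrisation of a cyclohexadienone; C9 from exo-face conjugate addition; C4 from a prolinol-derived amide auxiliary; C10 and C5 from anti iodolactonisation and axial hydrogen transfer; C3 from a bulky hydride; C8 retained and C6 equilibrated after the contraction; C16 from radical hydration on the exo face of ring D.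
- Numbering: gibberellane numbers are used throughout (C7 carboxyl carbon on C6, C19 lactone carbonyl on C4, C17 and C18 the methyls on C16 and C4); in the ring-B homologues C7 is the ring ketone carbon between C6 and C8.

Key step: step 21

Assumption: the (R)-2-(methoxymethyl)pyrrolidine amide is taken to direct iodomethane in step 13 to the C4 face required by the target, and the chosen ene-reductase is taken to give the (R)-enone; if either sense is opposite, the enantiomeric auxiliary or an enzyme of complementary selectivity is used.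

**Route**

Step 1
Reactants: 1 benzoic acid; 2 propargyl bromide (3-bromoprop-1-yne)
Product: 3 1-(prop-2-yn-1-yl)cyclohexa-2,5-diene-1-carboxylic acid
Conditions: Li, NH3(l)/THF, −78 °C; then 2, −78 °C to rt; NH4Cl, then aq. HCl
Reagents that add atoms: none
Why: Birch reduction of the benzoate should give a dienolate dianion that is alkylated at the ipso carbon (Birch reductive alkylation), making C8 quaternary but not yet stereogenic.

Step 2
Reactants: 3 1-(prop-2-yn-1-yl)cyclohexa-2,5-diene-1-carboxylic acid
Product: 4 methyl 1-(prop-2-yn-1-yl)cyclohexa-2,5-diene-1-carboxylate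
Conditions: MeI, K2CO3, DMF, rt
Reagents that add atoms: iodomethane [CH3]I
Why: O-alkylation of the carboxylate by iodomethane (esterification) should give the ester that later serves as the C7 acyl donor.

Step 3
Reactants: 4 methyl 1-(prop-2-yn-1-yl)cyclohexa-2,5-diene-1-carboxylate
Product: 5 methyl 4-oxo-1-(prop-2-yn-1-yl)cyclohexa-2,5-diene-1-carboxylate
Conditions: CrO3 (10 mol%), t-BuOOH (70% aq.), CH2Cl2, rt
Reagents that add atoms: tert-butyl hydroperoxide CC(C)(C)OO
Why: Chromium-catalysed oxidation of the doubly allylic CH2 of a 1,4-diene with a blocked quaternary carbon should give the cross-conjugated dienone (allylic oxidation) and leave ester and alkyne untouched.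

Step 4
Reactants: 5 methyl 4-oxo-1-(prop-2-yn-1-yl)cyclohexa-2,5-diene-1-carboxylate
Product: 6 methyl (R)-4-oxo-1-(prop-2-yn-1-yl)cyclohex-2-ene-1-carboxylate
Conditions: ene-reductase (old yellow enzyme family, variant selected for the R product), NADP+ (cat.), D-glucose, glucose dehydrogenase, phosphate buffer pH 7, DMSO (5%), 30 °C
Reagents that add atoms: none
Why: Flavin-dependent ene-reductases reduce one of the two enantiotopic enone arms of 4,4-disubstituted cyclohexadienones and stop at the enone (desymmetrising conjugate reduction), so the enzyme's choice of arm should set the absolute configuration of quaternary C8.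

Step 5
Reactants: 6 methyl (R)-4-oxo-1-(prop-2-yn-1-yl)cyclohex-2-ene-1-carboxylate
Product: 7 methyl (R)-4-(tert-butyldimethylsilyloxy)-1-(prop-2-yn-1-yl)cyclohexa-2,4-diene-1-carboxylate
Conditions: TBSOTf, Et3N, CH2Cl2, 0 °C
Reagents that add atoms: tert-butyldimethylsilyl trifluoromethanesulfonate CC(C)(C)[Si](C)(C)OS(=O)(=O)C(F)(F)F
Why: Soft enolisation can occur only at C13 because the gamma carbon C8 is quaternary, so the cross-conjugated 2-silyloxydiene should form regiospecifically (silyl enol ether formation).

Step 6
Reactants: 7 methyl (R)-4-(tert-butyldimethylsilyloxy)-1-(prop-2-yn-1-yl)cyclohexa-2,4-diene-1-carboxylate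
Product: 8 methyl (1R,5R)-6-methylidene-4-oxobicyclo[3.2.1]oct-2-ene-1-carboxylate
Conditions: (Ph3P)AuCl (5 mol%), AgBF4 (5 mol%), CH2Cl2/MeOH (10:1), rt
Reagents that add atoms: none
Why: The cationic gold complex formed from (Ph3P)AuCl and AgBF4 activates the alkyne for 5-exo-dig attack by the enol ether carbon C13 (Conia-ene-type carbocyclisation), which should close ring D with the 16-methylidene group, C13 being fixed by the bridge from C8.

Step 7
Reactants: 9 2-methoxy-6-methylbenzoic acid
Product: 10 3-iodo-6-methoxy-2-methylbenzoic acid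
Conditions: N-iodosuccinimide, CF3CO2H (cat.), MeCN, rt
Reagents that add atoms: N-iodosuccinimide O=C1CCC(=O)N1I
Why: Electrophilic aromatic iodination should go para to the methoxy group and ortho to the methyl group, the position activated by both donors.

Step 8
Reactants: 10 3-iodo-6-methoxy-2-methylbenzoic acid; 11 (R)-2-(methoxymethyl)pyrrolidine
Product: 13 (R)-(3-iodo-6-methoxy-2-methylphenyl)[2-(methoxymethyl)pyrrolidin-1-yl]methanone, via acid chloride 12 (not isolated)
Conditions: (COCl)2, DMF (cat.), CH2Cl2, 0 °C to rt; then 11, Et3N, CH2Cl2, 0 °C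
Reagents that add atoms: none
Why: The hindered acid is activated as its chloride and should acylate the secondary amine (amide formation) without touching the auxiliary stereocentre.

Step 9
Reactants: 8 methyl (1R,5R)-6-methylidene-4-oxobicyclo[3.2.1]oct-2-ene-1-carboxylate; 13 (R)-(3-iodo-6-methoxy-2-methylphenyl)[2-(methoxymethyl)pyrrolidin-1-yl]methanone
Product: 15 methyl 2-exo-aryl-6-methylidene-4-oxobicyclo[3.2.1]octane-1-carboxylate (aryl = 4-methoxy-2-methyl-3-[(R)-2-(methoxymethyl)pyrrolidine-1-carbonyl]phenyl on C9 anti to the C15–C16 bridge), via arylmagnesium chloride 14 (not isolated)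
Conditions: 13, i-PrMgCl·LiCl, THF, −20 °C; then CuBr·SMe2 (20 mol%), 8, THF, −78 to −20 °C; aq. NH4Cl
Reagents that add atoms: none
Why: Iodine–magnesium exchange and copper-catalysed 1,4-addition should deliver the aryl group to C9 from the exo face of the bicyclic enone, on the side of the one-carbon bridge C14 and opposite the C15–C16 bridge, which sets C9.

Step 10
Reactants: 15 methyl 2-exo-aryl-6-methylidene-4-oxobicyclo[3.2.1]octane-1-carboxylate
Product: 17 methyl 2-exo-aryl-6-methylidenebicyclo[3.2.1]octane-1-carboxylate (aryl as in 15; C12 is CH2), via C12 tosylhydrazone 16 (not isolated)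
Conditions: TsNHNH2, EtOH, 60 °C; concentrate; catecholborane, CHCl3, 0 °C; then NaOAc·3H2O, reflux
Reagents that add atoms: none
Why: Hydride reduction of the tosylhydrazone with loss of sulfinate and N2 (Caglioti-type deoxygenation) should turn the C12 carbonyl into CH2 under conditions that spare ester, amide and the exocyclic alkene.

Step 11
Reactants: 17 methyl 2-exo-aryl-6-methylidenebicyclo[3.2.1]octane-1-carboxylate
Product: 18 3-methoxy-7-oxo-18,20-dinorkaura-1,3,5(10),16-tetraen-19-oic acid (R)-2-(methoxymethyl)pyrrolidine amide (aromatic ring A; six-membered ring B; C8/C9/C13 as in the target)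
Conditions: LiN(iPr)2 (3 equiv), THF, −78 to 0 °C; aq. NH4Cl
Reagents that add atoms: none
Why: Lateral lithiation of the o-toluamide should give a benzylic anion at C6 that acylates the neighbouring C7 ester (intramolecular Claisen-type condensation) and closes ring B as a six-membered ketone, which is protected as its enolate until work-up.

Step 12
Reactants: 18 tetracyclic ketone
Product: 19 7,7-ethylenedioxy ketal of 18
Conditions: (Me3SiOCH2)2, Me3SiOTf (5 mol%), CH2Cl2, −78 to −20 °C
Reagents that add atoms: 1,2-bis(trimethylsilyloxy)ethane C[Si](C)(C)OCCO[Si](C)(C)C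
Why: Silyl-triflate-catalysed ketalisation should mask the C7 ketone at low temperature without isomerising the 16-ene.

Step 13
Reactants: 19 7,7-ethylenedioxy ketal of 18
Product: 20 3-methoxy-7,7-ethylenedioxy-20-norkaura-2,5(10),16-trien-19-oic acid (R)-2-(methoxymethyl)pyrrolidine amide (C4 bearing methyl C18 and the amide carbonyl C19 as in the target)
Conditions: K, NH3(l)/THF, t-BuOH (1 equiv), −78 °C; then MeI, −78 °C to rt
Reagents that add atoms: iodomethane [CH3]I
Why: Birch reduction of the benzamide should give an amide enolate at C4 that is methylated on carbon (asymmetric Birch reductive alkylation); the methoxy group and the C5 alkyl substituent should favour one enolate geometry, and the pyrrolidine side arm then shields one face, which sets C4.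

Step 14
Reactants: 20 Birch product
Product: 21 3-oxo-7,7-ethylenedioxy-20-norkaura-5(10),16-dien-19-oic acid (R)-2-(methoxymethyl)pyrrolidine amide (C4 as in 20)
Conditions: 1 M HCl, THF, 0 °C
Reagents that add atoms: water O
Why: Dilute acid should hydrolyse the enol ether to the C3 ketone much faster than the hindered dioxolane (enol ether hydrolysis).

Step 15
Reactants: 21 keto amide
Product: 22 10-hydroxy-5-iodo-3-oxo-7,7-ethylenedioxy-20-norkaur-16-en-19-oic acid 19,10-lactone (iodine on C5 trans to the lactone oxygen on C10)
Conditions: I2, NaHCO3, THF/H2O, rt, dark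
Reagents that add atoms: iodine [I][I]; water O
Why: Iodonium formation on C5=C10 and anti attack of the amide oxygen at C10 (iodolactonisation of a beta,gamma-unsaturated amide), then hydrolysis of the iminium ether, should give the bridged 19,10-lactone and release the auxiliary, with C10 set by the face that carries C19 and iodine trans-diaxial on C5.

Step 16
Reactants: 22 iodolactone
Product: 23 10-hydroxy-3-oxo-7,7-ethylenedioxy-20-norkaur-16-en-19-oic acid 19,10-lactone (C5 hydrogen trans to the lactone oxygen; C4/C5/C10 as in the target)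
Conditions: Bu3SnH, AIBN (cat.), benzene, 80 °C
Reagents that add atoms: none
Why: Radical deiodination passes through the tertiary C5 radical, which should take hydrogen along the axial direction on the face opposite the lactone bridge and give the trans-fused decalin-type A/B junction, which sets C5.

Step 17
Reactants: 23 keto lactone
Product: 24 3-hydroxy analogue of 23 (axial hydroxyl at C3 cis to the C5 hydrogen as in the target)
Conditions: LiBH(s-Bu)3, THF, −78 °C; aq. NH4Cl
Reagents that add atoms: none
Why: The bulky borohydride should attack the C3 ketone along the equatorial trajectory and give the axial alcohol cis to the C5 hydrogen (diastereoselective ketone reduction), while lactone and ketal are not reduced at low temperature.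

Step 18
Reactants: 24 hydroxy lactone
Product: 25 3-O-tert-butyldimethylsilyl ether of 24
Conditions: TBSOTf, 2,6-lutidine, CH2Cl2, 0 °C
Reagents that add atoms: tert-butyldimethylsilyl trifluoromethanesulfonate CC(C)(C)[Si](C)(C)OS(=O)(=O)C(F)(F)F
Why: Silylation of the hindered secondary alcohol should prevent retro-aldol epimerisation at C3 in the later basic steps.

Step 19
Reactants: 25 silyl ether ketal
Product: 26 3-(tert-butyldimethylsilyloxy)-10-hydroxy-7-oxo-20-norkaur-16-en-19-oic acid 19,10-lactone (six-membered ring B with C7 as ring ketone)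
Conditions: pyridinium p-toluenesulfonate (cat.), acetone/H2O, 55 °C
Reagents that add atoms: water O
Why: Mild acid-catalysed transketalisation should release the C7 ketone while silyl ether, lactone and 16-ene survive.

Step 20
Reactants: 26 7-oxo lactone
Product: 28 6-diazo derivative of 26, via 6-trifluoroacetyl ketone 27 (not isolated)
Conditions: LiN(SiMe3)2, THF, −78 °C; CF3CO2CH2CF3; aq. HCl work-up; then 4-acetamidobenzenesulfonyl azide, Et3N, H2O (1 equiv), MeCN, rt
Reagents that add atoms: 4-acetamidobenzenesulfonyl azide CC(=O)Nc1ccc(cc1)S(=O)(=O)N=[N+]=[N-]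
Why: C6 is the only enolisable position because C8 and the lactone alpha-carbon C4 are both quaternary, so trifluoroacetylation and azide transfer with loss of the trifluoroacetyl group (Regitz-type diazo transfer) should place the diazo group at C6.

Step 21
Reactants: 28 6-diazo-7-oxo lactone
Product: 30 3-(tert-butyldimethylsilyloxy)-10-hydroxy-20-norgibberell-16-ene-7,19-dioic acid 19,10-lactone 7-[2-(trimethylsilyl)ethyl] ester as C6 epimer mixture, via ketene 29 (not isolated)
Conditions: hν (medium-pressure Hg lamp, Pyrex filter), Me3SiCH2CH2OH (10 equiv), THF, 0 °C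
Reagents that add atoms: 2-(trimethylsilyl)ethanol C[Si](C)(C)CCO
Why: Irradiation of the cyclic alpha-diazo ketone, locked s-cis by the ring, expels N2 while the C7–C8 bond migrates to C6 (photochemical Wolff rearrangement), which forms the C6–C8 bond and gives ketene 29 that the alcohol captures as the ester. The closest known reaction type is the Wolff ring contraction of 2-diazocyclohexanones to cyclopentanecarboxylic esters, including ring B of kaurane-type polycycles. Ring B is closed as a five-membered ring by a 1,2-shift that expels C7 from the ring, not by an end-on cyclisation, so no Baldwin constraint applies. C8 migrates with retention and C4, C5, C9 and C10 are untouched. The new centre C6 arises on protonation of the ester enol, probably from the face remote from C4, and is not relied upon because step 22 equilibrates it. The step needs migration of C8 in preference to a 1,2-hydrogen shift from C5 or carbene C–H insertion, and the concerted pathway from the enforced s-cis geometry, with C8 the only migratable substituent on the carbonyl carbon, should secure this.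

Step 22
Reactants: 30 ring-contracted ester as C6 epimer mixture
Product: 31 3-(tert-butyldimethylsilyloxy)-10-hydroxy-20-norgibberell-16-ene-7,19-dioic acid 19,10-lactone 7-[2-(trimethylsilyl)ethyl] ester (natural C6 configuration; ester trans to C4)
Conditions: KOt-Bu (0.3 equiv), t-BuOH/THF, rt
Reagents that add atoms: none
Why: Reversible enolisation of the ester should equilibrate C6 to the isomer with the ester trans to C4 on the cyclopentane ring (thermodynamic epimerisation), which is the natural configuration.

Step 23
Reactants: 31 16-ene ester with natural C6 configuration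
Product: 32 3-(tert-butyldimethylsilyloxy)-10,16-dihydroxy-20-norgibberellane-7,19-dioic acid 19,10-lactone 7-[2-(trimethylsilyl)ethyl] ester (16-hydroxyl on the C14 side of ring D)
Conditions: Co(acac)2 (20 mol%), PhSiH3, O2 (1 atm), THF, rt
Reagents that add atoms: dioxygen O=O
Why: Hydrogen atom transfer from a cobalt hydride to the 1,1-disubstituted alkene gives the tertiary C16 radical, which O2 should trap on the exo face of ring D opposite the C9–C11–C12 bridge (Mukaiyama hydration), giving the Markovnikov tertiary alcohol and setting C16.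

Step 24
Reactants: 32 doubly protected 16-hydroxy ester
Product: 33 the target gibberellin (3,10,16-trihydroxy-20-norgibberellane-7,19-dioic acid 19,10-lactone)
Conditions: Bu4NF, AcOH, THF, rt to 40 °C; aq. citric acid
Reagents that add atoms: none
Why: Buffered fluoride should cleave the 2-(trimethylsilyl)ethyl ester by beta-elimination and the silyl ether by Si–F bond formation (fluoride deprotection) without epimerising C3.

**Compound list**

1 | benzoic acid | OC(=O)c1ccccc1 | starting material
2 | propargyl bromide (3-bromoprop-1-yne) | BrCC#C | starting material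
3 | 1-(prop-2-yn-1-yl)cyclohexa-2,5-diene-1-carboxylic acid | OC(=O)C1(CC#C)C=CCC=C1 | intermediate
4 | methyl 1-(prop-2-yn-1-yl)cyclohexa-2,5-diene-1-carboxylate | COC(=O)C1(CC#C)C=CCC=C1 | intermediate
5 | methyl 4-oxo-1-(prop-2-yn-1-yl)cyclohexa-2,5-diene-1-carboxylate | COC(=O)C1(CC#C)C=CC(=O)C=C1 | intermediate
6 | methyl (R)-4-oxo-1-(prop-2-yn-1-yl)cyclohex-2-ene-1-carboxylate | C1=CC(=O)CC[C@]1(CC#C)C(=O)OC | intermediate
7 | methyl (R)-4-(tert-butyldimethylsilyloxy)-1-(prop-2-yn-1-yl)cyclohexa-2,4-diene-1-carboxylate | C1=CC(O[Si](C)(C)C(C)(C)C)=CC[C@]1(CC#C)C(=O)OC | intermediate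
8 | methyl (1R,5R)-6-methylidene-4-oxobicyclo[3.2.1]oct-2-ene-1-carboxylate | C1=CC(=O)[C@@H]2C[C@]1(CC2=C)C(=O)OC | intermediate
9 | 2-methoxy-6-methylbenzoic acid | COc1cccc(C)c1C(=O)O | starting material
10 | 3-iodo-6-methoxy-2-methylbenzoic acid | COc1ccc(I)c(C)c1C(=O)O | intermediate
11 | (R)-2-(methoxymethyl)pyrrolidine | COC[C@H]1CCCN1 | starting material
12 | 3-iodo-6-methoxy-2-methylbenzoyl chloride | COc1ccc(I)c(C)c1C(=O)Cl | intermediate
13 | (R)-(3-iodo-6-methoxy-2-methylphenyl)[2-(methoxymethyl)pyrrolidin-1-yl]methanone | COC[C@H]1CCCN1C(=O)c1c(C)c(I)ccc1OC | intermediate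
14 | arylmagnesium chloride from 13 (Mg in place of I) | COC[C@H]1CCCN1C(=O)c1c(C)c([Mg]Cl)ccc1OC | intermediate
15 | methyl 2-exo-aryl-6-methylidene-4-oxobicyclo[3.2.1]octane-1-carboxylate (aryl = 4-methoxy-2-methyl-3-[(R)-2-(methoxymethyl)pyrrolidine-1-carbonyl]phenyl on C9 anti to the C15–C16 bridge) | COc1ccc([C@@H]2CC(=O)[C@@H]3C[C@]2(CC3=C)C(=O)OC)c(C)c1C(=O)N1CCC[C@@H]1COC | intermediate
16 | C12 tosylhydrazone of 15 | COc1ccc([C@@H]2CC(=NNS(=O)(=O)c3ccc(C)cc3)[C@@H]4C[C@]2(CC4=C)C(=O)OC)c(C)c1C(=O)N1CCC[C@@H]1COC | intermediate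
17 | methyl 2-exo-aryl-6-methylidenebicyclo[3.2.1]octane-1-carboxylate (aryl as in 15; C12 is CH2) | COc1ccc([C@@H]2CC[C@@H]3C[C@]2(CC3=C)C(=O)OC)c(C)c1C(=O)N1CCC[C@@H]1COC | intermediate
18 | 3-methoxy-7-oxo-18,20-dinorkaura-1,3,5(10),16-tetraen-19-oic acid (R)-2-(methoxymethyl)pyrrolidine amide (aromatic ring A; six-membered ring B; C8/C9/C13 as in the target) | COc1ccc2[C@@H]3CC[C@@H]4C[C@]3(CC4=C)C(=O)Cc2c1C(=O)N1CCC[C@@H]1COC | intermediate
19 | 7,7-ethylenedioxy ketal of 18 | COc1ccc2[C@@H]3CC[C@@H]4C[C@]3(CC4=C)C5(OCCO5)Cc2c1C(=O)N1CCC[C@@H]1COC | intermediate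
20 | 3-methoxy-7,7-ethylenedioxy-20-norkaura-2,5(10),16-trien-19-oic acid (R)-2-(methoxymethyl)pyrrolidine amide (C4 bearing methyl C18 and the amide carbonyl C19 as in the target) | C[C@@]1(C(=O)N2CCC[C@@H]2COC)C(OC)=CCC3=C1CC4(OCCO4)[C@@]5(CC6=C)C[C@H]6CC[C@@H]35 | intermediate
21 | 3-oxo-7,7-ethylenedioxy-20-norkaura-5(10),16-dien-19-oic acid (R)-2-(methoxymethyl)pyrrolidine amide (C4 as in 20) | C[C@@]1(C(=O)N2CCC[C@@H]2COC)C(=O)CCC3=C1CC4(OCCO4)[C@@]5(CC6=C)C[C@H]6CC[C@@H]35 | intermediate
22 | 10-hydroxy-5-iodo-3-oxo-7,7-ethylenedioxy-20-norkaur-16-en-19-oic acid 19,10-lactone (iodine on C5 trans to the lactone oxygen on C10) | C[C@@]12C(=O)O[C@]3(CCC1=O)[C@@H]1CC[C@@H]4C[C@]1(CC4=C)C5(OCCO5)C[C@@]32I | intermediate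
23 | 10-hydroxy-3-oxo-7,7-ethylenedioxy-20-norkaur-16-en-19-oic acid 19,10-lactone (C5 hydrogen trans to the lactone oxygen; C4/C5/C10 as in the target) | C[C@@]12C(=O)O[C@]3(CCC1=O)[C@@H]1CC[C@@H]4C[C@]1(CC4=C)C5(OCCO5)C[C@@H]32 | intermediate
24 | 3-hydroxy analogue of 23 (axial hydroxyl at C3 cis to the C5 hydrogen as in the target) | C[C@@]12C(=O)O[C@]3(CC[C@@H]1O)[C@@H]1CC[C@@H]4C[C@]1(CC4=C)C5(OCCO5)C[C@@H]32 | intermediate
25 | 3-O-tert-butyldimethylsilyl ether of 24 | C[C@@]12C(=O)O[C@]3(CC[C@@H]1O[Si](C)(C)C(C)(C)C)[C@@H]1CC[C@@H]4C[C@]1(CC4=C)C5(OCCO5)C[C@@H]32 | intermediate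
26 | 3-(tert-butyldimethylsilyloxy)-10-hydroxy-7-oxo-20-norkaur-16-en-19-oic acid 19,10-lactone (six-membered ring B with C7 as ring ketone) | C[C@@]12C(=O)O[C@]3(CC[C@@H]1O[Si](C)(C)C(C)(C)C)[C@@H]1CC[C@@H]4C[C@]1(CC4=C)C(=O)C[C@@H]32 | intermediate
27 | 6-trifluoroacetyl derivative of 26 | C[C@@]12C(=O)O[C@]3(CC[C@@H]1O[Si](C)(C)C(C)(C)C)[C@@H]1CC[C@@H]4C[C@]1(CC4=C)C(=O)C(C(=O)C(F)(F)F)[C@@H]32 | intermediate
28 | 6-diazo derivative of 26 | C[C@@]12C(=O)O[C@]3(CC[C@@H]1O[Si](C)(C)C(C)(C)C)[C@@H]1CC[C@@H]4C[C@]1(CC4=C)C(=O)C(=[N+]=[N-])[C@@H]32 | intermediate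
29 | ketene: ring-contracted 20-norgibberell-16-ene with C6=C7=O (3-O-TBS; 19,10-lactone) | C[C@@]12C(=O)O[C@]3(CC[C@@H]1O[Si](C)(C)C(C)(C)C)[C@@H]1CC[C@@H]4C[C@]1(CC4=C)C(=C=O)[C@@H]32 | intermediate
30 | 3-(tert-butyldimethylsilyloxy)-10-hydroxy-20-norgibberell-16-ene-7,19-dioic acid 19,10-lactone 7-[2-(trimethylsilyl)ethyl] ester as C6 epimer mixture | C[C@@]12C(=O)O[C@]3(CC[C@@H]1O[Si](C)(C)C(C)(C)C)[C@@H]1CC[C@@H]4C[C@]1(CC4=C)C(C(=O)OCC[Si](C)(C)C)[C@@H]32 | intermediate
31 | 3-(tert-butyldimethylsilyloxy)-10-hydroxy-20-norgibberell-16-ene-7,19-dioic acid 19,10-lactone 7-[2-(trimethylsilyl)ethyl] ester (natural C6 configuration; ester trans to C4) | C[C@@]12C(=O)O[C@]3(CC[C@@H]1O[Si](C)(C)C(C)(C)C)[C@@H]1CC[C@@H]4C[C@]1(CC4=C)[C@@H](C(=O)OCC[Si](C)(C)C)[C@@H]32 | intermediate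
32 | 3-(tert-butyldimethylsilyloxy)-10,16-dihydroxy-20-norgibberellane-7,19-dioic acid 19,10-lactone 7-[2-(trimethylsilyl)ethyl] ester (16-hydroxyl on the C14 side of ring D) | C[C@@]12C(=O)O[C@]3(CC[C@@H]1O[Si](C)(C)C(C)(C)C)[C@@H]1CC[C@@H]4C[C@]1(C[C@@]4(C)O)[C@@H](C(=O)OCC[Si](C)(C)C)[C@@H]32 | intermediate
33 | the target gibberellin: 3,10,16-trihydroxy-20-norgibberellane-7,19-dioic acid 19,10-lactone (3-hydroxyl axial and cis to the C5 hydrogen; 16-hydroxyl on the C14 side of ring D; configuration as in the SMILES) | C[C@@]12C(=O)O[C@]3(CC[C@@H]1O)[C@@H]1CC[C@@H]4C[C@]1(C[C@@]4(C)O)[C@@H](C(=O)O)[C@@H]32 | target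

**Step count and risks**

Total: 24 steps. Longest linear sequence: 22 steps (steps 1–6 and 9–24, from benzoic acid); steps 7 and 8 make the aryl fragment.

Most likely to fail, step 13: facial selectivity in the methylation of the Birch enolate may be poor, because the two ortho substituents may not lock a single amide enolate geometry; over-reduction is also possible. Fallback, setting out from F7 (made as in steps 8–12 from 2-(methoxymethyl)pyrrolidine, with the enantiomer chosen so that the methylation below gives keto amide F8 with the target's configuration at C4) and returning at 22: the Birch reduction is run without alkylation (K, NH3, t-BuOH, NH4Cl quench) to give the C4–H dihydro amide F1. Dilute HCl should hydrolyse the enol ether to the beta-keto amide F2. Methylation of its metal-chelated enolate (NaH, MeI, THF, 0 °C) would then set C4 under the control of a rigid chelate between the enolate oxygen and the amide oxygen, not of the Birch enolate geometry, and give F8, which is taken to 22 as in step 15.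

Second, step 9: the conjugate addition may fail through steric congestion at C9, next to the quaternary bridgehead, with competing 1,2-addition or enolisation. Fallback, setting out from 8 and 13 and returning at 15: palladium-catalysed hydroarylation (reductive Heck reaction; Pd(OAc)2, HCO2Na, Bu4NCl, DMF, 60 °C). The arylpalladium species from 13 should insert the enone from the exo face and the palladium enolate is reduced by formate, giving 15 directly; this fallback makes no new compound (F0).

Third, step 4: the enzymatic desymmetrisation may give insufficient conversion or enantioselectivity with this ester- and alkyne-substituted dienone, or over-reduce. Fallback, setting out from 5 and returning at 15: resolution in place of asymmetric catalysis. Non-selective mono-reduction with LiBH(s-Bu)3 (1 equiv, THF, −78 °C) should give racemic enone F3. Silylation and gold cyclisation as in steps 5 and 6 would give racemic silyl dienol ether F4 and racemic bicyclic enone F5. Addition of the enantiopure aryl Grignard reagent from 13 under the conditions of step 9 should then give 15 together with its diastereomer F6 (opposite configuration at C8, C9 and C13). The auxiliary already present should allow their separation by chromatography.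

Further compounds
F1 | step 13 | C4–H dihydro derivative of F7 (3-methoxy-7,7-ethylenedioxy-2,5(10),16-triene amide without the C18 methyl) | O=C(C1C(OC)=CCC2=C1CC3(OCCO3)[C@@]4(CC5=C)C[C@H]5CC[C@@H]24)N1CCCC1COC
F2 | step 13 | C4–H analogue of F8 (beta-keto amide) | O=C(C1C(=O)CCC2=C1CC3(OCCO3)[C@@]4(CC5=C)C[C@H]5CC[C@@H]24)N1CCCC1COC
F0 | step 9 | none | none
F3 | step 4 | racemic methyl 4-oxo-1-(prop-2-yn-1-yl)cyclohex-2-ene-1-carboxylate | C#CCC1(C(=O)OC)CCC(=O)C=C1
F4 | step 4 | racemic methyl 4-(tert-butyldimethylsilyloxy)-1-(prop-2-yn-1-yl)cyclohexa-2,4-diene-1-carboxylate | C#CCC1(C(=O)OC)CC=C(O[Si](C)(C)C(C)(C)C)C=C1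
F5 | step 4 | racemic methyl 6-methylidene-4-oxobicyclo[3.2.1]oct-2-ene-1-carboxylate | C=C1CC2(C(=O)OC)CC1C(=O)C=C2
F6 | step 4 | diastereomer of 15 with opposite configuration at C8/C9/C13 | COc1ccc([C@H]2CC(=O)[C@H]3C[C@@]2(CC3=C)C(=O)OC)c(C)c1C(=O)N1CCC[C@@H]1COC
F7 | step 13 | 3-methoxy-7,7-ethylenedioxy-18,20-dinorkaura-1,3,5(10),16-tetraen-19-oic acid 2-(methoxymethyl)pyrrolidine amide (the structures of F1, F2, F7 and F8 do not show the hand of the auxiliary) | COc1ccc2[C@@H]3CC[C@@H]4C[C@]3(CC4=C)C5(OCCO5)Cc2c1C(=O)N1CCCC1COC
F8 | step 13 | 3-oxo-7,7-ethylenedioxy-20-norkaura-5(10),16-dien-19-oic acid 2-(methoxymethyl)pyrrolidine amide (C4 as in the target; auxiliary as in F7) | C[C@@]1(C(=O)N2CCCC2COC)C(=O)CCC3=C1CC4(OCCO4)[C@@]5(CC6=C)C[C@H]6CC[C@@H]35
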